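The data are simulated with made-up constants, noise included.

I have no rate constants for this flask, so I look in the readings for something that holds still.

| setting | north | north-west | south-west | flask |
|---|---|---|---|---|
| Z | 0.020 M (fed, over 15 min) | 0.031 M (fed, over 15 min) | 0.014 M (fed, over 15 min) | 0.014 M (fed, over 15 min) |
| E | 0.021 M | 0.021 M | 0.011 M | 0.0210 M |
| remark | run made earlier | run made earlier | run made earlier |  |
| time |  |  |  | 2.5 h |

| run | time / h | Q / % | Z / % |
|---|---|---|---|
| north | 0.0500 | 6.6 | 10.5 |
| north | 0.100 | 11.5 | 17.1 |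
| north | 0.200 | 13.2 | 34.8 |
| north | 0.417 | 6.1 | 31.7 |
| north | 0.667 | 4.1 | 24.8 |
| north | 1.33 | 3.6 | 22.6 |
| north | 2.50 | 3.4 | 22.1 |
| north-west | 0.0500 | 7.0 | 11.2 |
| north-west | 0.100 | 10.2 | 19.7 |
| north-west | 0.200 | 10.6 | 41.0 |
| north-west | 0.417 | 4.4 | 46.6 |
| north-west | 0.667 | 2.8 | 42.4 |
| north-west | 1.33 | 3.1 | 40.5 |
| north-west | 2.50 | 2.6 | 41.0 |
| south-west | 0.0500 | 4.1 | 13.2 |
| south-west | 0.133 | 10.9 | 29.0 |
| south-west | 0.417 | 5.2 | 42.4 |
| south-west | 1.00 | 2.9 | 35.1 |
| south-west | 2.50 | 3.3 | 33.6 |

(readings scatter by 0.3 percentage points)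

- the numbers in the tables scatter with a standard deviation of 0.3 percentage points
- percentages count the whole charge, also what has not yet gone in

* the best time, 2.5 h at the latest, for Q
* the amount of Q, in percent of the Z charged, at that time

Call M the percent of the charge found neither as Z nor as Q. At 2.50 h in the north run, the tail ratio r = M/Q is 21.9. The north-west run, with more Z, gives 21.7, and the south-west run gives 19.1, but each Q in these ratios carries a scatter of 0.3 percentage points.

So I freeze r: late on, Q is 4.36% of the Z that has reacted, and I expect that of this flask. But at 0.200 h in the north run, with the feed unfinished, Q was 29.2% of the reacted Z. So Q in the north run passes through an excess, kinetic against thermodynamic control, and that reading is its highest; I expect the peak of this flask near the end of the feed too.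

My rule gives no height. The forecast gives 15.5% (13.5% to 18.5%) at 0.2 h (0.15 h to 0.26 h): “The maximum should come just before the feed ends”.

The flask peaks at 14.9% at 0.225 h.

    Q ⇌ J (K = 21.8, k = 0.312 min⁻¹)
    Z + E ⇌ Q + D (K = 0.432, k = 25.7 M⁻¹ min⁻¹)

By the step between them alone, both ways together, Q and J relax with a half-life of 2.12 min, short against 2.5 h. At 2.50 h the flask holds 12.5% of Z, so r gives Q as 3.82%, and it stands at 3.84%. The neighbour charged with 0.056 M of Z ends with 64.5% of Z, so r gives 1.55%, and its Q stands at 1.56%.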